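## Retrosynthetic overview

1. Target ⇐ fivefold desilylation of a fully silylated dimer; the C(tertiary)–O(enol) bond joining the two halves ⇐ acid-promoted opening of an (S)-trisubstituted epoxide on one butenolide half by the free enol OH of the prenylated half.
2. Both halves ⇐ one (R)-iodo-butenolide: Stille prenylation gives the nucleophile; enol silylation, nickel/photoredox decarboxylative arylation with a D-malic-acid-derived hydroxy lactone, and epoxide closure with inversion give the electrophile.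
3. Butenolide ring ⇐ methanolysis/lactonization of a dioxolanone keto ester; its quaternary C–C bond ⇐ a new visible-light radical-polar crossover coupling of a tyrosine-derived Seebach silyl ketene acetal with an α-chloro arylpyruvate (made by a Darzens reaction).
4. Stereocentres: both quaternary carbons from 3-iodo-L-tyrosine (self-regeneration of stereocentres through the tert-butyl acetal); the carbinol from D-malic acid.
5. Ring order: dioxolanone template → butenolide (made once, used for both halves) → epoxide (transient); all arenes are bought.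

Assumption: TIPS = triisopropylsilyl; 4-(triisopropylsilyloxy)benzaldehyde is taken as a catalogue compound (otherwise one silylation of 4-hydroxybenzaldehyde); 3-iodo-L-tyrosine and D-malic acid are inexpensive catalogue compounds.

## Route

Step 1
Reactants: 1 3-iodo-L-tyrosine
Product: 2 (S)-2-hydroxy-3-(4-hydroxy-3-iodophenyl)propanoic acid
Conditions: NaNO2, 1 M H2SO4, H2O/1,4-dioxane, 0 °C → rt
Reagents that add atoms: water O
Why: Diazotization of the α-amino acid (Van Slyke type): the carboxylate displaces N2 to an α-lactone that water reopens, so OH replaces NH2 with net retention (double inversion) and the bought S centre is kept.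

Step 2
Reactants: 2 (S)-2-hydroxy-3-(4-hydroxy-3-iodophenyl)propanoic acid
Product: 3 (2S,5S)-2-tert-butyl-5-(4-hydroxy-3-iodobenzyl)-1,3-dioxolan-4-one
Conditions: t-BuCHO (3 equiv), TsOH·H2O (5 mol %), pentane/CH2Cl2, reflux, Dean–Stark; recrystallisation
Reagents that add atoms: pivalaldehyde CC(C)(C)C=O
Why: Acid-catalysed acetalization (Seebach self-regeneration-of-stereocentres template): the existing S centre steers the new acetal carbon to the thermodynamically preferred cis-2,5 arrangement, and the cis isomer is purified by recrystallisation.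

Step 3
Reactants: 3 (2S,5S)-2-tert-butyl-5-(4-hydroxy-3-iodobenzyl)-1,3-dioxolan-4-one
Product: 4 (2S,5S)-2-tert-butyl-5-[3-iodo-4-(triisopropylsilyloxy)benzyl]-1,3-dioxolan-4-one
Conditions: TIPSOTf, 2,6-lutidine, CH2Cl2, 0 °C
Reagents that add atoms: triisopropylsilyl triflate CC(C)[Si](OS(=O)(=O)C(F)(F)F)(C(C)C)C(C)C
Why: Phenol silylation with a non-nucleophilic base leaves the acylal untouched and gives a bulky, base-tolerant aryl silyl ether for the enolization, photoredox and methanolysis steps.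

Step 4
Reactants: 5 4-(triisopropylsilyloxy)benzaldehyde; 6 methyl dichloroacetate
Product: 8 methyl 3-chloro-2-oxo-3-[4-(triisopropylsilyloxy)phenyl]propanoate (racemic), via chloroglycidic ester 7 (not isolated)
Conditions: NaOMe (1.1 equiv), Et2O/MeOH, −10 °C → rt; then PhMe, 60 °C
Reagents that add atoms: none
Why: Darzens condensation of the dichloroacetate anion with the aldehyde gives the α-chloroglycidic ester, which undergoes the usual ring opening with 1,2-chloride shift (helped by the electron-rich arene) to the β-chloro-α-keto ester; its racemic centre is erased later.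

Step 5
Reactants: 4 (2S,5S)-2-tert-butyl-5-[3-iodo-4-(triisopropylsilyloxy)benzyl]-1,3-dioxolan-4-one; 8 methyl 3-chloro-2-oxo-3-[4-(triisopropylsilyloxy)phenyl]propanoate
Product: 10 (2S,5R)-2-tert-butyl-5-[3-iodo-4-(triisopropylsilyloxy)benzyl]-5-{3-methoxy-2,3-dioxo-1-[4-(triisopropylsilyloxy)phenyl]propyl}-1,3-dioxolan-4-one (both epimers at the benzylic CH), via silyl ketene acetal 9 (not isolated)
Conditions: LiN(SiMe3)2 (1.05 equiv), TMSCl (1.3 equiv), THF, −78 → 0 °C; then 8 (1.5 equiv), [Ir(ppy)2(dtbbpy)]PF6 (1 mol %), MeCN, 450 nm LEDs, rt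
Reagents that add atoms: none
Why: Proposed new method: visible-light radical-polar crossover alkylation of a Seebach-type silyl ketene acetal, in which the excited trivalent iridium photocatalyst (or a chain carrier) reduces 8 with loss of chloride to an electrophilic benzylic α-keto radical that adds to the electron-rich C5 of 9 on the face anti to the tert-butyl group (the same facial bias as enolate alkylations of this template, so the new bond takes the place of the former C–H and the quaternary centre is R), and the resulting α,α-dioxygenated radical is oxidized by tetravalent iridium or by 8 to a silyloxocarbenium ion that loses the silyl group to chloride and regenerates the dioxolanone; the closest known reaction types are the photoredox α-alkylation of enol silanes and silyl ketene acetals with α-halocarbonyl compounds and the thermal enolate alkylation of dioxolanones, and the new element is radical C–C bond formation at the fully substituted carbon of this chiral template, which avoids the polar attack on the keto carbonyl that a lithium enolate would suffer.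

Step 6
Reactants: 10 (2S,5R)-2-tert-butyl-5-[3-iodo-4-(triisopropylsilyloxy)benzyl]-5-{3-methoxy-2,3-dioxo-1-[4-(triisopropylsilyloxy)phenyl]propyl}-1,3-dioxolan-4-one
Product: 12 methyl (R)-4-hydroxy-2-[3-iodo-4-(triisopropylsilyloxy)benzyl]-5-oxo-3-[4-(triisopropylsilyloxy)phenyl]-2,5-dihydrofuran-2-carboxylate, via hydroxy diester 11 (not isolated)
Conditions: K2CO3 (1.5 equiv), MeOH/THF, 0 °C → rt; 1 M HCl work-up
Reagents that add atoms: methanol CO
Why: Base-mediated methanolysis of the acylal (methoxide attacks the dioxolanone carbonyl and the hemiacetal alkoxide loses pivalaldehyde) is followed by 5-exo lactonization of the tertiary alkoxide onto the keto ester and enolization to the conjugated 3-hydroxybutenolide, whose enolate is the thermodynamic sink and blocks retro-aldol cleavage, so the R quaternary centre is untouched and the aryl TIPS ethers survive.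

Step 7
Reactants: 12 methyl (R)-4-hydroxy-2-[3-iodo-4-(triisopropylsilyloxy)benzyl]-5-oxo-3-[4-(triisopropylsilyloxy)phenyl]-2,5-dihydrofuran-2-carboxylate
Product: 13 methyl (R)-4-hydroxy-2-[3-(3-methylbut-2-en-1-yl)-4-(triisopropylsilyloxy)benzyl]-5-oxo-3-[4-(triisopropylsilyloxy)phenyl]-2,5-dihydrofuran-2-carboxylate
Conditions: Pd(PPh3)4 (5 mol %), tributyl(3-methylbut-2-en-1-yl)stannane (1.5 equiv), DMF, 90 °C
Reagents that add atoms: tributyl(3-methylbut-2-en-1-yl)stannane CC(C)=CC[Sn](CCCC)(CCCC)CCCC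
Why: Stille cross-coupling: zerovalent palladium inserts into the aryl iodide and the prenyl group is transferred from tin at its unsubstituted terminus, giving the linear ortho-prenyl arene under neutral, fluoride-free conditions that leave the enol, esters and silyl ethers alone.

Step 8
Reactants: 12 methyl (R)-4-hydroxy-2-[3-iodo-4-(triisopropylsilyloxy)benzyl]-5-oxo-3-[4-(triisopropylsilyloxy)phenyl]-2,5-dihydrofuran-2-carboxylate
Product: 14 methyl (R)-2-[3-iodo-4-(triisopropylsilyloxy)benzyl]-5-oxo-4-(triisopropylsilyloxy)-3-[4-(triisopropylsilyloxy)phenyl]-2,5-dihydrofuran-2-carboxylate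
Conditions: TIPSOTf, 2,6-lutidine, CH2Cl2, 0 °C
Reagents that add atoms: triisopropylsilyl triflate CC(C)[Si](OS(=O)(=O)C(F)(F)F)(C(C)C)C(C)C
Why: Silylation of the enol hydroxyl masks the only remaining acidic O–H, so this half can neither act as the nucleophile in the dimerization nor be sulfonylated in the epoxide-forming step.

Step 9
Reactants: 15 D-malic acid
Product: 16 (R)-2-(2,2-dimethyl-5-oxo-1,3-dioxolan-4-yl)acetic acid
Conditions: Me2C(OMe)2, TsOH·H2O (cat.), rt
Reagents that add atoms: 2,2-dimethoxypropane COC(C)(C)OC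
Why: Acid-catalysed transacetalization ties the α-hydroxy acid unit into the five-membered dioxolanone and leaves the distal carboxylic acid free, with no bond to the R centre broken.

Step 10
Reactants: 16 (R)-2-(2,2-dimethyl-5-oxo-1,3-dioxolan-4-yl)acetic acid
Product: 18 (R)-4-hydroxy-5,5-dimethyldihydrofuran-2(3H)-one, via dihydroxy acid 17 (not isolated)
Conditions: MeMgBr (5 equiv), THF, −20 °C → rt; then 2 M HCl, rt
Reagents that add atoms: methylmagnesium bromide C[Mg]Br
Why: Grignard addition: the magnesium carboxylate is inert while the activated dioxolanone carbonyl takes up two methyl groups, and acidic work-up releases acetone and lactonizes the γ-hydroxy acid, the R carbinol being a spectator.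

Step 11
Reactants: 14 methyl (R)-2-[3-iodo-4-(triisopropylsilyloxy)benzyl]-5-oxo-4-(triisopropylsilyloxy)-3-[4-(triisopropylsilyloxy)phenyl]-2,5-dihydrofuran-2-carboxylate; 18 (R)-4-hydroxy-5,5-dimethyldihydrofuran-2(3H)-one
Product: 20 methyl (R)-2-{3-[(R)-2,3-dihydroxy-3-methylbutyl]-4-(triisopropylsilyloxy)benzyl}-5-oxo-4-(triisopropylsilyloxy)-3-[4-(triisopropylsilyloxy)phenyl]-2,5-dihydrofuran-2-carboxylate, via cesium carboxylate 19 (not isolated)
Conditions: 18 (2 equiv), CsOH·H2O (2 equiv), MeOH, rt, evaporate; then 14, Ir[dF(CF3)ppy]2(dtbbpy)PF6 (2 mol %), NiCl2·glyme (10 mol %), dtbbpy (15 mol %), DMSO, 450 nm LEDs, rt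
Reagents that add atoms: none
Why: Nickel/photoredox decarboxylative C(sp3)–C(sp2) cross-coupling: the excited iridium photocatalyst oxidizes the carboxylate, loss of CO2 gives a primary β-hydroxyalkyl radical that is captured by the arylnickel species formed from the aryl iodide and reductively eliminated, the carbinol centre staying R because no bond to it is touched.

Step 12
Reactants: 20 methyl (R)-2-{3-[(R)-2,3-dihydroxy-3-methylbutyl]-4-(triisopropylsilyloxy)benzyl}-5-oxo-4-(triisopropylsilyloxy)-3-[4-(triisopropylsilyloxy)phenyl]-2,5-dihydrofuran-2-carboxylate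
Product: 22 methyl (R)-2-{3-{[(S)-3,3-dimethyloxiran-2-yl]methyl}-4-(triisopropylsilyloxy)benzyl}-5-oxo-4-(triisopropylsilyloxy)-3-[4-(triisopropylsilyloxy)phenyl]-2,5-dihydrofuran-2-carboxylate, via secondary mesylate 21 (not isolated)
Conditions: MsCl (1.1 equiv), Et3N, CH2Cl2, −20 °C; then NaH (1.2 equiv), THF, 0 °C
Reagents that add atoms: none
Why: Selective sulfonylation of the secondary hydroxyl followed by intramolecular Williamson displacement by the tertiary alkoxide (3-exo-tet, SN2) closes the epoxide with clean inversion, turning the R carbinol into the S epoxide carbon.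

Step 13
Reactants: 22 methyl (R)-2-{3-{[(S)-3,3-dimethyloxiran-2-yl]methyl}-4-(triisopropylsilyloxy)benzyl}-5-oxo-4-(triisopropylsilyloxy)-3-[4-(triisopropylsilyloxy)phenyl]-2,5-dihydrofuran-2-carboxylate; 13 methyl (R)-4-hydroxy-2-[3-(3-methylbut-2-en-1-yl)-4-(triisopropylsilyloxy)benzyl]-5-oxo-3-[4-(triisopropylsilyloxy)phenyl]-2,5-dihydrofuran-2-carboxylate
Product: 23 penta-TIPS ether of the target (all four phenols and the enol of the epoxide-derived half silylated; secondary carbinol free)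
Conditions: 13 (1.5 equiv), (PhO)2P(O)OH (10 mol %), (CF3)2CHOH/CH2Cl2 1:1, 4 Å MS, 0 °C → rt
Reagents that add atoms: none
Why: Acid-promoted SN1-like epoxide opening: Brønsted/hydrogen-bond activation in hexafluoroisopropanol polarizes the tertiary C–O bond so that the enol oxygen of 13 (the only free O–H present) attacks the tertiary carbon, the C–O bond at the secondary carbon stays intact (S carbinol), and the bulky silyl groups on every other oxygen, including the ortho aryl oxygen, disfavour intramolecular trapping.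

Step 14
Reactants: 23 penta-TIPS ether of the target
Product: 24 Asperbutenolide A
Conditions: Bu4NF (6 equiv), AcOH (6 equiv), THF, 0 °C → rt
Reagents that add atoms: none
Why: Fluoride-mediated cleavage of the four aryl and one enol silyl ethers under acetic acid buffering frees all hydroxyls without touching the prenyl group, the tertiary ether, the esters or any stereocentre.

## Compound list

1 | 3-iodo-L-tyrosine | N[C@@H](Cc1ccc(O)c(I)c1)C(=O)O | starting material
2 | (S)-2-hydroxy-3-(4-hydroxy-3-iodophenyl)propanoic acid | O[C@@H](Cc1ccc(O)c(I)c1)C(=O)O | intermediate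
3 | (2S,5S)-2-tert-butyl-5-(4-hydroxy-3-iodobenzyl)-1,3-dioxolan-4-one | CC(C)(C)[C@H]1O[C@@H](Cc2ccc(O)c(I)c2)C(=O)O1 | intermediate
4 | (2S,5S)-2-tert-butyl-5-[3-iodo-4-(triisopropylsilyloxy)benzyl]-1,3-dioxolan-4-one | CC(C)(C)[C@H]1O[C@@H](Cc2ccc(O[Si](C(C)C)(C(C)C)C(C)C)c(I)c2)C(=O)O1 | intermediate
5 | 4-(triisopropylsilyloxy)benzaldehyde | O=Cc1ccc(O[Si](C(C)C)(C(C)C)C(C)C)cc1 | starting material
6 | methyl dichloroacetate | COC(=O)C(Cl)Cl | starting material
7 | methyl 2-chloro-3-[4-(triisopropylsilyloxy)phenyl]oxirane-2-carboxylate (racemic, not isolated) | COC(=O)C1(Cl)OC1c1ccc(O[Si](C(C)C)(C(C)C)C(C)C)cc1 | intermediate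
8 | methyl 3-chloro-2-oxo-3-[4-(triisopropylsilyloxy)phenyl]propanoate (racemic) | COC(=O)C(=O)C(Cl)c1ccc(O[Si](C(C)C)(C(C)C)C(C)C)cc1 | intermediate
9 | (S)-2-tert-butyl-5-[3-iodo-4-(triisopropylsilyloxy)benzyl]-4-(trimethylsilyloxy)-1,3-dioxole (not isolated) | CC(C)(C)[C@H]1OC(Cc2ccc(O[Si](C(C)C)(C(C)C)C(C)C)c(I)c2)=C(O[Si](C)(C)C)O1 | intermediate
10 | (2S,5R)-2-tert-butyl-5-[3-iodo-4-(triisopropylsilyloxy)benzyl]-5-{3-methoxy-2,3-dioxo-1-[4-(triisopropylsilyloxy)phenyl]propyl}-1,3-dioxolan-4-one (epimers at the benzylic CH) | CC(C)(C)[C@H]1O[C@@](C(c2ccc(O[Si](C(C)C)(C(C)C)C(C)C)cc2)C(=O)C(=O)OC)(Cc2ccc(O[Si](C(C)C)(C(C)C)C(C)C)c(I)c2)C(=O)O1 | intermediate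
11 | dimethyl (2R)-2-hydroxy-2-[3-iodo-4-(triisopropylsilyloxy)benzyl]-4-oxo-3-[4-(triisopropylsilyloxy)phenyl]pentanedioate (not isolated) | COC(=O)C(=O)C(c1ccc(O[Si](C(C)C)(C(C)C)C(C)C)cc1)[C@](O)(Cc1ccc(O[Si](C(C)C)(C(C)C)C(C)C)c(I)c1)C(=O)OC | intermediate
12 | methyl (R)-4-hydroxy-2-[3-iodo-4-(triisopropylsilyloxy)benzyl]-5-oxo-3-[4-(triisopropylsilyloxy)phenyl]-2,5-dihydrofuran-2-carboxylate | COC(=O)[C@]1(Cc2ccc(O[Si](C(C)C)(C(C)C)C(C)C)c(I)c2)OC(=O)C(O)=C1c1ccc(O[Si](C(C)C)(C(C)C)C(C)C)cc1 | intermediate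
13 | methyl (R)-4-hydroxy-2-[3-(3-methylbut-2-en-1-yl)-4-(triisopropylsilyloxy)benzyl]-5-oxo-3-[4-(triisopropylsilyloxy)phenyl]-2,5-dihydrofuran-2-carboxylate | COC(=O)[C@]1(Cc2ccc(O[Si](C(C)C)(C(C)C)C(C)C)c(CC=C(C)C)c2)OC(=O)C(O)=C1c1ccc(O[Si](C(C)C)(C(C)C)C(C)C)cc1 | intermediate
14 | methyl (R)-2-[3-iodo-4-(triisopropylsilyloxy)benzyl]-5-oxo-4-(triisopropylsilyloxy)-3-[4-(triisopropylsilyloxy)phenyl]-2,5-dihydrofuran-2-carboxylate | COC(=O)[C@]1(Cc2ccc(O[Si](C(C)C)(C(C)C)C(C)C)c(I)c2)OC(=O)C(O[Si](C(C)C)(C(C)C)C(C)C)=C1c1ccc(O[Si](C(C)C)(C(C)C)C(C)C)cc1 | intermediate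
15 | D-malic acid, (R)-2-hydroxybutanedioic acid | O[C@H](CC(=O)O)C(=O)O | starting material
16 | (R)-2-(2,2-dimethyl-5-oxo-1,3-dioxolan-4-yl)acetic acid | CC1(C)O[C@H](CC(=O)O)C(=O)O1 | intermediate
17 | (R)-3,4-dihydroxy-4-methylpentanoic acid (not isolated) | CC(C)(O)[C@H](O)CC(=O)O | intermediate
18 | (R)-4-hydroxy-5,5-dimethyldihydrofuran-2(3H)-one | CC1(C)OC(=O)C[C@H]1O | intermediate
19 | cesium (R)-3,4-dihydroxy-4-methylpentanoate (not isolated) | CC(C)(O)[C@H](O)CC(=O)[O-].[Cs+] | intermediate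
20 | methyl (R)-2-{3-[(R)-2,3-dihydroxy-3-methylbutyl]-4-(triisopropylsilyloxy)benzyl}-5-oxo-4-(triisopropylsilyloxy)-3-[4-(triisopropylsilyloxy)phenyl]-2,5-dihydrofuran-2-carboxylate | COC(=O)[C@]1(Cc2ccc(O[Si](C(C)C)(C(C)C)C(C)C)c(C[C@@H](O)C(C)(C)O)c2)OC(=O)C(O[Si](C(C)C)(C(C)C)C(C)C)=C1c1ccc(O[Si](C(C)C)(C(C)C)C(C)C)cc1 | intermediate
21 | methyl (R)-2-{3-[(R)-3-hydroxy-3-methyl-2-(methylsulfonyloxy)butyl]-4-(triisopropylsilyloxy)benzyl}-5-oxo-4-(triisopropylsilyloxy)-3-[4-(triisopropylsilyloxy)phenyl]-2,5-dihydrofuran-2-carboxylate (not isolated) | COC(=O)[C@]1(Cc2ccc(O[Si](C(C)C)(C(C)C)C(C)C)c(C[C@@H](OS(C)(=O)=O)C(C)(C)O)c2)OC(=O)C(O[Si](C(C)C)(C(C)C)C(C)C)=C1c1ccc(O[Si](C(C)C)(C(C)C)C(C)C)cc1 | intermediate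
22 | methyl (R)-2-{3-{[(S)-3,3-dimethyloxiran-2-yl]methyl}-4-(triisopropylsilyloxy)benzyl}-5-oxo-4-(triisopropylsilyloxy)-3-[4-(triisopropylsilyloxy)phenyl]-2,5-dihydrofuran-2-carboxylate | COC(=O)[C@]1(Cc2ccc(O[Si](C(C)C)(C(C)C)C(C)C)c(C[C@@H]3OC3(C)C)c2)OC(=O)C(O[Si](C(C)C)(C(C)C)C(C)C)=C1c1ccc(O[Si](C(C)C)(C(C)C)C(C)C)cc1 | intermediate
23 | penta-TIPS ether of the target (four aryl O–TIPS, one enol O–TIPS, free S carbinol) | COC(=O)[C@]1(Cc2ccc(O[Si](C(C)C)(C(C)C)C(C)C)c(C[C@H](O)C(C)(C)OC3=C(c4ccc(O[Si](C(C)C)(C(C)C)C(C)C)cc4)[C@](Cc4ccc(O[Si](C(C)C)(C(C)C)C(C)C)c(CC=C(C)C)c4)(C(=O)OC)OC3=O)c2)OC(=O)C(O[Si](C(C)C)(C(C)C)C(C)C)=C1c1ccc(O[Si](C(C)C)(C(C)C)C(C)C)cc1 | intermediate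
24 | Asperbutenolide A | COC(=O)[C@]1(Cc2ccc(O)c(C[C@H](O)C(C)(C)OC3=C(c4ccc(O)cc4)[C@](Cc4ccc(O)c(CC=C(C)C)c4)(C(=O)OC)OC3=O)c2)OC(=O)C(O)=C1c1ccc(O)cc1 | target

## Step count and risks

Total: 14 steps. Longest linear sequence: 10 steps (1 → 2 → 3 → 4 → 10 → 12 → 14 → 20 → 22 → 23 → 24; steps 1, 2, 3, 5, 6, 8, 11, 12, 13, 14).

The three steps most likely to fail:

**Step 5 (the proposed new photochemical coupling).** Risks are slow radical addition to the fully substituted ketene-acetal carbon, a background polar attack of 9 on the keto carbonyl of 8, and reduction of 8 without coupling. The fallback is known chemistry, a silicon-tethered oxidative enolate coupling. It sets out from 4 and 8 and comes back at 10. Zinc dust in acetic acid removes the chlorine of 8 to give methyl 2-oxo-3-[4-(triisopropylsilyloxy)phenyl]propanoate F1. Dioxolanone 4 is deprotonated (LiN(iPr)2, THF, −78 °C) and quenched with excess Me2SiCl2 to the chlorodimethylsilyl ketene acetal F2. The sodium enolate of F1 (NaN(SiMe3)2) displaces the chloride on silicon to give the unsymmetrical silyl bis-enol ether F3. Oxidation with (NH4)2Ce(NO3)6 and NaHCO3 in MeCN at −10 °C joins the two enol carbons intramolecularly, again anti to the tert-butyl group, and delivers 10.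

**Step 11 (decarboxylative arylation).** The radical is a primary, non-stabilized one and the aryl iodide carries a bulky ortho silyloxy group. The fallback replaces the photochemical free-carboxylate coupling by a thermal nickel/zinc reductive coupling of a redox-active ester, which tolerates ortho-substituted aryl iodides better. It sets out from 18 and 14 and comes back at 20. Lactone 18 is opened and protected (2,2-dimethoxypropane, MeOH, TsOH) as methyl 2-[(4R)-2,2,5,5-tetramethyl-1,3-dioxolan-4-yl]acetate F4, saponified (LiOH, then mild acid) to 2-[(4R)-2,2,5,5-tetramethyl-1,3-dioxolan-4-yl]acetic acid F5, and esterified with N-hydroxyphthalimide (N,N'-diisopropylcarbodiimide) to the N-acyloxyphthalimide F6. Coupling of F6 with 14 (NiBr2·glyme, dtbbpy, Zn, DMA, rt) gives the acetonide-protected side-chain arene F7, and 80% aqueous AcOH at 40 °C removes the acetonide to give 20.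

**Step 13 (ether-forming union).** Risks are hydride shift of the activated epoxide to a ketone, trapping by the ortho silyloxy oxygen, and low reactivity of the hindered enol. The fallback forms the tertiary C–O bond by cobalt-hydride Markovnikov hydroalkoxylation of an isopropenyl group, before the prenyl group is present. It sets out from 22 and 12 and comes back at 24. Epoxide 22 is isomerized (Et3SiOTf, 2,6-lutidine, then DBU) to the allylic triethylsilyl ether F8, with the C–O bond at the stereocentre untouched. Hydroalkoxylation of F8 with the enol OH of 12 (Co(salen) with salen = N,N'-bis(3,5-di-tert-butylsalicylidene)ethane-1,2-diamine dianion as an achiral divalent cobalt catalyst, N-fluoro-2,4,6-trimethylpyridinium tetrafluoroborate, PhSiH3, CH2Cl2, 0 °C) gives the iodinated dimer triethylsilyl ether F9. Stille prenylation under the conditions of step 7 gives the prenylated dimer triethylsilyl ether F10, and the fluoride conditions of step 14 remove the triethylsilyl group together with the TIPS groups to give 24.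

## Further compounds

F1 | step 5 | methyl 2-oxo-3-[4-(triisopropylsilyloxy)phenyl]propanoate | COC(=O)C(=O)Cc1ccc(O[Si](C(C)C)(C(C)C)C(C)C)cc1
F2 | step 5 | (S)-2-tert-butyl-4-[chloro(dimethyl)silyloxy]-5-[3-iodo-4-(triisopropylsilyloxy)benzyl]-1,3-dioxole | CC(C)(C)[C@H]1OC(Cc2ccc(O[Si](C(C)C)(C(C)C)C(C)C)c(I)c2)=C(O[Si](C)(C)Cl)O1
F3 | step 5 | unsymmetrical dimethylsilyl bis-enol ether of 4 and F1 (Z enol of the pyruvate) | CC(C)(C)[C@H]1OC(Cc2ccc(O[Si](C(C)C)(C(C)C)C(C)C)c(I)c2)=C(O[Si](C)(C)O/C(C(=O)OC)=C\c2ccc(O[Si](C(C)C)(C(C)C)C(C)C)cc2)O1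
F4 | step 11 | methyl 2-[(4R)-2,2,5,5-tetramethyl-1,3-dioxolan-4-yl]acetate | COC(=O)C[C@H]1OC(C)(C)OC1(C)C
F5 | step 11 | 2-[(4R)-2,2,5,5-tetramethyl-1,3-dioxolan-4-yl]acetic acid | OC(=O)C[C@H]1OC(C)(C)OC1(C)C
F6 | step 11 | 1,3-dioxoisoindolin-2-yl 2-[(4R)-2,2,5,5-tetramethyl-1,3-dioxolan-4-yl]acetate | O=C(C[C@H]1OC(C)(C)OC1(C)C)ON1C(=O)c2ccccc2C1=O
F7 | step 11 | methyl (R)-5-oxo-2-{3-{[(4R)-2,2,5,5-tetramethyl-1,3-dioxolan-4-yl]methyl}-4-(triisopropylsilyloxy)benzyl}-4-(triisopropylsilyloxy)-3-[4-(triisopropylsilyloxy)phenyl]-2,5-dihydrofuran-2-carboxylate | COC(=O)[C@]1(Cc2ccc(O[Si](C(C)C)(C(C)C)C(C)C)c(C[C@H]3OC(C)(C)OC3(C)C)c2)OC(=O)C(O[Si](C(C)C)(C(C)C)C(C)C)=C1c1ccc(O[Si](C(C)C)(C(C)C)C(C)C)cc1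
F8 | step 13 | methyl (R)-2-{3-[(S)-3-methyl-2-(triethylsilyloxy)but-3-en-1-yl]-4-(triisopropylsilyloxy)benzyl}-5-oxo-4-(triisopropylsilyloxy)-3-[4-(triisopropylsilyloxy)phenyl]-2,5-dihydrofuran-2-carboxylate | COC(=O)[C@]1(Cc2ccc(O[Si](C(C)C)(C(C)C)C(C)C)c(C[C@H](O[Si](CC)(CC)CC)C(C)=C)c2)OC(=O)C(O[Si](C(C)C)(C(C)C)C(C)C)=C1c1ccc(O[Si](C(C)C)(C(C)C)C(C)C)cc1
F9 | step 13 | iodinated dimer triethylsilyl ether (as 23 but with iodine in place of prenyl and O–SiEt3 on the S carbinol) | COC(=O)[C@]1(Cc2ccc(O[Si](C(C)C)(C(C)C)C(C)C)c(C[C@H](O[Si](CC)(CC)CC)C(C)(C)OC3=C(c4ccc(O[Si](C(C)C)(C(C)C)C(C)C)cc4)[C@](Cc4ccc(O[Si](C(C)C)(C(C)C)C(C)C)c(I)c4)(C(=O)OC)OC3=O)c2)OC(=O)C(O[Si](C(C)C)(C(C)C)C(C)C)=C1c1ccc(O[Si](C(C)C)(C(C)C)C(C)C)cc1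
F10 | step 13 | prenylated dimer triethylsilyl ether (as 23 with O–SiEt3 on the S carbinol) | COC(=O)[C@]1(Cc2ccc(O[Si](C(C)C)(C(C)C)C(C)C)c(C[C@H](O[Si](CC)(CC)CC)C(C)(C)OC3=C(c4ccc(O[Si](C(C)C)(C(C)C)C(C)C)cc4)[C@](Cc4ccc(O[Si](C(C)C)(C(C)C)C(C)C)c(CC=C(C)C)c4)(C(=O)OC)OC3=O)c2)OC(=O)C(O[Si](C(C)C)(C(C)C)C(C)C)=C1c1ccc(O[Si](C(C)C)(C(C)C)C(C)C)cc1
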